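In the target, C8 is bonded at once to the aryl ether oxygen O4' of ring B and to the carbinol carbon C7 that bears ring A. Cutting O4'–C8 and C7–C8 together therefore treats C8 as a carbene carbon and leaves three partners: sinapic acid (1) as its methyl ester 2 (the phenol), syringaldehyde (3) as its acetate 4 (the aldehyde) and ethyl diazoacetate (5). A single Rh2(OAc)4/chiral phosphoric acid co-catalysed coupling (phenol capture of the carbene to oxonium ylide 6, then aldol-type trapping by 4) should form both bonds and both stereocentres, giving ester 7 with the full skeleton; one iBu2AlH reduction then gives the target 8.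

Key step: step 3

Remark on numbering: ring A is the aryl group on C7, ring B carries O4', C9 is the carbon on C8 that becomes CH2OH, and C7'–C9' is the propenyl chain of ring B.

Remark on descriptors: in ester 7 the CO2Et group outranks C7 at C8, so the centre that is 8R in the target is labelled 2S in 7; the spatial arrangement (erythro, anti in the zigzag drawing) is the same and the reduction does not touch it.

Assumption: which enantiomer of the phosphoric acid delivers the (2S,3S) ester cannot be derived from the substrates; the route is written with the (R)-acid, and its mirror image would be used if a first trial shows the opposite sense.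

Step 1
Reactants: 1 sinapic acid [(E)-3-(4-hydroxy-3,5-dimethoxyphenyl)prop-2-enoic acid]
Product: 2 methyl sinapate [methyl (E)-3-(4-hydroxy-3,5-dimethoxyphenyl)prop-2-enoate]
Conditions: MeOH, H2SO4 (cat.), reflux
Reagents that add atoms: methanol, CO
Why: Fischer esterification in excess methanol should convert the acid into the methyl ester while the phenol and the (E)-alkene stay untouched.

Step 2
Reactants: 3 syringaldehyde (4-hydroxy-3,5-dimethoxybenzaldehyde)
Product: 4 4-acetoxy-3,5-dimethoxybenzaldehyde (4-formyl-2,6-dimethoxyphenyl acetate)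
Conditions: Ac2O, 4-(dimethylamino)pyridine (cat.), pyridine, 0 °C to rt
Reagents that add atoms: acetic anhydride, CC(=O)OC(C)=O
Why: O-acetylation of the phenol by nucleophilic acyl-transfer catalysis should be clean, since the aldehyde has no competing nucleophilic site.

Step 3
Reactants: 2 methyl sinapate; 4 4-acetoxy-3,5-dimethoxybenzaldehyde; 5 ethyl diazoacetate
Product: 7 ethyl (2S,3S)-3-(4-acetoxy-3,5-dimethoxyphenyl)-2-{2,6-dimethoxy-4-[(E)-3-methoxy-3-oxoprop-1-en-1-yl]phenoxy}-3-hydroxypropanoate, via oxonium ylide 6 (not isolated)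
Conditions: Rh2(OAc)4 (2 mol%), (R)-3,3'-bis(2,4,6-triisopropylphenyl)-1,1'-binaphthyl-2,2'-diyl hydrogen phosphate (10 mol%), 4 Å MS, CH2Cl2, 0 °C; 5 (1.5 equiv) added over 6 h by syringe pump to 4 (1.0 equiv) and 2 (1.3 equiv)
Reagents that add atoms: none
Why: Proposed new method: Rh2(OAc)4 expels N2 from 5 and the rhodium-bound carbene is captured by the phenolic oxygen of 2 to give oxonium ylide 6 (in equilibrium with its enol), which, held by the phosphoric acid through the enol O–H while the same acid protonates the carbonyl of 4, should add through C8 to the aldehyde faster than the 1,2-proton shift that would end in plain O–H insertion, so that O4'–C8 and C7–C8 form in one operation. The closest known reaction type is the Rh2(OAc)4/chiral Brønsted acid co-catalysed three-component trapping of alcohol-derived oxonium ylides from aryl diazoacetates with aldehydes or imines; an acceptor-only diazoacetate, a 2,6-disubstituted phenol and this benzaldehyde lie outside that scope. No ring is closed. Both stereocentres arise in the acid-bound aldol transition state: the 3,3'-aryl groups of the (R)-acid are relied on to select the aldehyde face (C7, S) and the enol face (C8, 2S in the ester, the 8R arrangement of the target), and the erythro (anti) relation should follow from placing ring A away from the bulky 2,6-dimethoxyaryloxy group. The step needs chemoselectivity for the phenol O–H and for trapping over proton transfer: the alkene of 2 is deactivated towards cyclopropanation by its ester, the acetoxy and two meta methoxy groups make 4 an electrophilic aldehyde, and slow addition of 5 with 2 in slight excess limits carbene dimerisation and insertion into the new C7 hydroxyl.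

Step 4
Reactants: 7 ethyl (2S,3S)-3-(4-acetoxy-3,5-dimethoxyphenyl)-2-{2,6-dimethoxy-4-[(E)-3-methoxy-3-oxoprop-1-en-1-yl]phenoxy}-3-hydroxypropanoate
Product: 8 (1S,2R)-1-(4-hydroxy-3,5-dimethoxyphenyl)-2-{4-[(E)-3-hydroxyprop-1-en-1-yl]-2,6-dimethoxyphenoxy}propane-1,3-diol (the 7S,8R erythro target)
Conditions: iBu2AlH (9 equiv), CH2Cl2, −78 to 0 °C; then MeOH, aq. potassium sodium tartrate (KNaC4H4O6)
Reagents that add atoms: none
Why: Hydride reduction with iBu2AlH (1,2-selective on the conjugated methyl ester, full reduction of the ethyl ester, reductive cleavage of the aryl acetate) should convert all three acyl groups in one operation without breaking any bond at C7 or C8 or touching the (E)-alkene, so both stereocentres are carried through (C8 becomes R by priority only), and the near-neutral tartrate work-up avoids quinone methide formation at C7.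

Compound list
1 | sinapic acid, (E)-3-(4-hydroxy-3,5-dimethoxyphenyl)prop-2-enoic acid | COc1cc(/C=C/C(=O)O)cc(OC)c1O | starting material
2 | methyl sinapate, methyl (E)-3-(4-hydroxy-3,5-dimethoxyphenyl)prop-2-enoate | COC(=O)/C=C/c1cc(OC)c(O)c(OC)c1 | intermediate
3 | syringaldehyde, 4-hydroxy-3,5-dimethoxybenzaldehyde | COc1cc(C=O)cc(OC)c1O | starting material
4 | 4-acetoxy-3,5-dimethoxybenzaldehyde | COc1cc(C=O)cc(OC)c1OC(C)=O | intermediate
5 | ethyl diazoacetate | CCOC(=O)C=[N+]=[N-] | starting material
6 | oxonium ylide from 2 and the carbene of 5 (drawn metal-free; not isolated) | CCOC(=O)[CH-][OH+]c1c(OC)cc(/C=C/C(=O)OC)cc1OC | intermediate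
7 | ethyl (2S,3S)-3-(4-acetoxy-3,5-dimethoxyphenyl)-2-{2,6-dimethoxy-4-[(E)-3-methoxy-3-oxoprop-1-en-1-yl]phenoxy}-3-hydroxypropanoate | COc1cc([C@H](O)[C@@H](C(=O)OCC)Oc2c(OC)cc(/C=C/C(=O)OC)cc2OC)cc(OC)c1OC(C)=O | intermediate
8 | (1S,2R)-1-(4-hydroxy-3,5-dimethoxyphenyl)-2-{4-[(E)-3-hydroxyprop-1-en-1-yl]-2,6-dimethoxyphenoxy}propane-1,3-diol | COc1cc([C@H](O)[C@@H](CO)Oc2c(OC)cc(/C=C/CO)cc2OC)cc(OC)c1O | target

Total step count: 4. Longest linear sequence: 3 steps (1 → 2 → 7 → 8, or 3 → 4 → 7 → 8).

Steps most likely to fail

Step 3 (Proposed new method). The 1,2-proton shift of ylide 6 may outrun aldol trapping, so that only O–H insertion occurs, or trapping may proceed with poor control of the erythro relation or of the absolute sense. The fallback is an auxiliary-controlled aldol sequence of known reactions that sets out from 2 (with 4 as the aldehyde) and rejoins the route at 8. Phenol 2 is O-alkylated with (S)-4-benzyl-3-(bromoacetyl)oxazolidin-2-one (K2CO3, acetone, rt) to give the aryloxyacetyl imide F1. Its (Z)-boron enolate (Bu2BOTf, iPr2NEt, CH2Cl2, −78 °C) adds to 4 in an Evans syn-aldol reaction to give the (2S,3R) syn-aldol adduct F2, in which C8 already has the target arrangement and C7 is epimeric. A Mitsunobu esterification (4-nitrobenzoic acid, PPh3, diisopropyl azodicarboxylate, THF, 0 °C) inverts C7 to give the (2S,3S) 4-nitrobenzoate F3; the allylic strain of the imide keeps the C8 hydrogen poorly acidic and so disfavours elimination. LiBH4 (THF–MeOH, 0 °C) removes the auxiliary reductively to give the primary alcohol F4; partial loss of an acyl group at this stage is harmless. iBu2AlH under the conditions of step 4 then reduces the methyl ester and cleaves the acetate and the 4-nitrobenzoate to give 8.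

Step 4. Reduction may stall at the hindered C9 ester, the aluminium aldolate may fragment by retro-aldol on warming, or C7 may epimerise through a quinone methide once the phenol is free. The fallback changes the protecting-group plan, sets out from 7 and returns at 8. The C7 hydroxyl of 7 is silylated (tBuMe2SiOTf, 2,6-lutidine, CH2Cl2, 0 °C) to give the silyl ether F5, which can no longer undergo retro-aldol cleavage. iBu2AlH reduction as in step 4 gives the silyl-protected triol F6, whose C7 silyloxy group is a poor leaving group. Bu4NF buffered with AcOH (THF, 0 °C) then releases 8.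

Step 1. Conversion may stop at the esterification equilibrium, or the electron-rich styrene may suffer acid-promoted oligomerisation or drift of alkene geometry on prolonged heating. The fallback builds the alkene instead of esterifying the acid: it sets out from 3 and arrives at 2. Wittig olefination of syringaldehyde 3 with the stabilised ylide Ph3P=CHCO2Me (toluene, reflux) should give the (E)-ester 2 directly, the free phenol being tolerated.

Further compounds
F1 | step 3 | (S)-4-benzyl-3-{2-[2,6-dimethoxy-4-((E)-3-methoxy-3-oxoprop-1-en-1-yl)phenoxy]acetyl}oxazolidin-2-one | COC(=O)/C=C/c1cc(OC)c(OCC(=O)N2[C@@H](Cc3ccccc3)COC2=O)c(OC)c1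
F2 | step 3 | (S)-4-benzyl-3-[(2S,3R)-3-(4-acetoxy-3,5-dimethoxyphenyl)-2-{2,6-dimethoxy-4-[(E)-3-methoxy-3-oxoprop-1-en-1-yl]phenoxy}-3-hydroxypropanoyl]oxazolidin-2-one | COc1cc([C@@H](O)[C@@H](C(=O)N3[C@@H](Cc4ccccc4)COC3=O)Oc2c(OC)cc(/C=C/C(=O)OC)cc2OC)cc(OC)c1OC(C)=O
F3 | step 3 | (1S,2S)-1-(4-acetoxy-3,5-dimethoxyphenyl)-3-[(S)-4-benzyl-2-oxooxazolidin-3-yl]-2-{2,6-dimethoxy-4-[(E)-3-methoxy-3-oxoprop-1-en-1-yl]phenoxy}-3-oxopropyl 4-nitrobenzoate | COc1cc([C@H](OC(=O)c5ccc(cc5)[N+](=O)[O-])[C@@H](C(=O)N3[C@@H](Cc4ccccc4)COC3=O)Oc2c(OC)cc(/C=C/C(=O)OC)cc2OC)cc(OC)c1OC(C)=O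
F4 | step 3 | (1S,2R)-1-(4-acetoxy-3,5-dimethoxyphenyl)-2-{2,6-dimethoxy-4-[(E)-3-methoxy-3-oxoprop-1-en-1-yl]phenoxy}-3-hydroxypropyl 4-nitrobenzoate | COc1cc([C@H](OC(=O)c3ccc(cc3)[N+](=O)[O-])[C@@H](CO)Oc2c(OC)cc(/C=C/C(=O)OC)cc2OC)cc(OC)c1OC(C)=O
F5 | step 4 | ethyl (2S,3S)-3-(4-acetoxy-3,5-dimethoxyphenyl)-3-(tert-butyldimethylsilyloxy)-2-{2,6-dimethoxy-4-[(E)-3-methoxy-3-oxoprop-1-en-1-yl]phenoxy}propanoate | COc1cc([C@H](O[Si](C)(C)C(C)(C)C)[C@@H](C(=O)OCC)Oc2c(OC)cc(/C=C/C(=O)OC)cc2OC)cc(OC)c1OC(C)=O
F6 | step 4 | (2R,3S)-3-(tert-butyldimethylsilyloxy)-3-(4-hydroxy-3,5-dimethoxyphenyl)-2-{4-[(E)-3-hydroxyprop-1-en-1-yl]-2,6-dimethoxyphenoxy}propan-1-ol | COc1cc([C@H](O[Si](C)(C)C(C)(C)C)[C@@H](CO)Oc2c(OC)cc(/C=C/CO)cc2OC)cc(OC)c1O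
F0 | step 1 | none | none
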